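**Plan**

- Ring letters: A = the trioxygenated ring, B = the para-phenylene ring, C = the 1,2,3-trisubstituted ring with one OH, D = the ortho-phenylene ring. The retrosynthesis first cuts the bond between the ring-A carbon and the ether oxygen of the A–O–B diaryl ether, which opens the 17-membered ring. It then cuts the outer ring-A C–OH (from C–Br), both CH2–CH2 bridges (Wittig, then hydrogenation) and the C–O–D ether (SNAr).
- Enabling feature: on ring A the ether carbon and the carbon of the outer OH are the two ortho positions of the central phenolic oxygen. Ring A therefore maps onto a 4-alkyl-2,6-dibromophenol: anodic oxidation lets the ring-B phenol oxygen replace one ortho bromine (bromodienone, then zinc), and the second bromine later becomes the outer OH.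
- Helpers: two chlorines on ring B keep that phenol as the non-oxidised O-nucleophile and block C–C coupling; they leave by hydrogenolysis. The ring-C OH stays as OMe until the last step.
- Forward order: B–C stilbene, C–O–D ether, D–A stilbene, saturation and debenzylation, dibromination of ring A, anodic macrocyclisation (the only ring formed), Br to OH, dechlorination, demethylation.
- Stereochemistry: the target has no stereogenic element. Alkene geometry is irrelevant (both alkenes are hydrogenated) and the one transient stereocentre of the dienone is erased on reduction.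

Key step: step 9

Remark: the target has no stereocentre and the 17-membered ring is taken as conformationally mobile, so it is treated as one achiral compound and no asymmetric step is needed.

**Route**

Step 1
Reactants: 1 3,5-dichloro-4-hydroxybenzaldehyde
Product: 2 4-(benzyloxy)-3,5-dichlorobenzaldehyde
Conditions: BnBr, K2CO3, DMF, 60 °C
Reagents that add atoms: benzyl bromide, BrCc1ccccc1
Why: Williamson etherification of the acidic 2,6-dichlorophenol should proceed cleanly and masks the ring-B phenol through the base-mediated steps that follow.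

Step 2
Reactants: 3 2-hydroxy-3-methoxybenzyl alcohol
Product: 4 (2-hydroxy-3-methoxybenzyl)triphenylphosphonium bromide
Conditions: PPh3·HBr, MeCN, reflux
Reagents that add atoms: triphenylphosphine hydrobromide, [Br-].[PH+](c1ccccc1)(c1ccccc1)c1ccccc1
Why: Phosphonium salt formation from an o-hydroxybenzyl alcohol, which ionises readily under HBr (o-quinone methide or benzylic cation) and is trapped by PPh3.

Step 3
Reactants: 4 (2-hydroxy-3-methoxybenzyl)triphenylphosphonium bromide; 2 4-(benzyloxy)-3,5-dichlorobenzaldehyde
Product: 5 2-[(E)-2-(4-benzyloxy-3,5-dichlorophenyl)ethenyl]-6-methoxyphenol (E/Z mixture expected; E drawn)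
Conditions: KOtBu (2.2 equiv), THF, 0 °C to rt; aq. HCl work-up
Reagents that add atoms: none
Why: Wittig olefination of the phenoxide-ylide formed with two equivalents of base should give the o-hydroxystilbene; its geometry is of no consequence because the alkene is hydrogenated in step 7.

Step 4
Reactants: 5 2-[(E)-2-(4-benzyloxy-3,5-dichlorophenyl)ethenyl]-6-methoxyphenol; 6 2-fluorobenzaldehyde
Product: 7 2-{2-[(E)-2-(4-benzyloxy-3,5-dichlorophenyl)ethenyl]-6-methoxyphenoxy}benzaldehyde
Conditions: K2CO3, DMF, 120 °C
Reagents that add atoms: none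
Why: SNAr of the only free phenoxide on the ortho-formyl-activated fluoroarene should form the C–O–D diaryl ether, the unactivated aryl chlorides and the benzyl ether being inert.

Step 5
Reactants: 8 4-(benzyloxy)benzyl chloride
Product: 9 [4-(benzyloxy)benzyl]triphenylphosphonium chloride
Conditions: PPh3, toluene, reflux
Reagents that add atoms: triphenylphosphine, c1ccc(cc1)P(c1ccccc1)c1ccccc1
Why: SN2 quaternisation of triphenylphosphine by a reactive p-alkoxybenzyl chloride should give the salt, which precipitates.

Step 6
Reactants: 7 2-{2-[(E)-2-(4-benzyloxy-3,5-dichlorophenyl)ethenyl]-6-methoxyphenoxy}benzaldehyde; 9 [4-(benzyloxy)benzyl]triphenylphosphonium chloride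
Product: 10 2-(benzyloxy)-1,3-dichloro-5-[(E)-2-(2-{2-[(E)-2-(4-benzyloxyphenyl)ethenyl]phenoxy}-3-methoxyphenyl)ethenyl]benzene (E/Z mixtures expected; E,E drawn)
Conditions: KOtBu, THF, 0 °C to rt
Reagents that add atoms: none
Why: Wittig olefination of the non-enolisable aryl aldehyde with the semistabilised benzylic ylide should attach ring A; again the alkene geometry does not matter.

Step 7
Reactants: 10 the bis-stilbene bis(benzyl ether)
Product: 11 2,6-dichloro-4-[2-(2-{2-[2-(4-hydroxyphenyl)ethyl]phenoxy}-3-methoxyphenyl)ethyl]phenol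
Conditions: H2 (1 atm), 10% Pd/C, EtOAc with a little AcOH, rt, stopped when uptake ends
Reagents that add atoms: none
Why: Catalytic hydrogenation of both alkenes with concurrent hydrogenolysis of both O-benzyl groups should occur under base-free, slightly acidic conditions, under which aryl chlorides are cleaved only slowly.

Step 8
Reactants: 11 2,6-dichloro-4-[2-(2-{2-[2-(4-hydroxyphenyl)ethyl]phenoxy}-3-methoxyphenyl)ethyl]phenol
Product: 12 2,6-dibromo-4-[2-(2-{2-[2-(3,5-dichloro-4-hydroxyphenyl)ethyl]-6-methoxyphenoxy}phenyl)ethyl]phenol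
Conditions: NBS (2.05 equiv), cat. i-Pr2NH, CH2Cl2, 0 °C, dark
Reagents that add atoms: N-bromosuccinimide, O=C1CCC(=O)N1Br
Why: Amine-mediated ortho-selective electrophilic bromination should touch only the ring-A phenol, because the ring-B phenol has no free ortho or para position and the aryl ether rings C and D are far less activated.

Step 9
Reactants: 12 2,6-dibromo-4-[2-(2-{2-[2-(3,5-dichloro-4-hydroxyphenyl)ethyl]-6-methoxyphenoxy}phenyl)ethyl]phenol
Product: 14 bromophenol macrocycle (target ring system with Br in place of the outer ring-A OH; two Cl on ring B flanking the new ether oxygen; OMe on ring C), via bromodienone macrocycle 13 (not isolated)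
Conditions: anodic oxidation, glassy-carbon anode, Pt cathode, undivided cell, 0.1 M LiClO4 in MeOH–CH2Cl2, low constant current at the first wave of the dibromophenol (about +1.0 V vs SCE, ca. 2.2 F/mol), 12 fed slowly to ≤1 mM, 0 °C; then Zn dust, AcOH–THF, rt
Reagents that add atoms: none
Why: Two-electron anodic oxidation of the ring-A 2,6-dibromophenol should give a phenoxonium ion (via the phenoxyl radical), which the ring-B phenol oxygen captures at a bromine-bearing ortho carbon to form the 6-aryloxy-2,6-dibromocyclohexa-2,4-dienone 13; zinc then cleaves the C–Br bond alpha to the carbonyl and the enolate tautomerises to the o-aryloxyphenol 14. The closest known reaction type is the anodic (or thallium(III)) oxidative coupling of o,o'-dihalophenols to diaryl ethers through halodienones and zinc reduction, as used for isodityrosine-type ethers and their macrocycles. The 17-membered ring closes by intramolecular O-attack of the tethered phenol on the ring-A dienyl cation (macro-etherification, formally 17-endo with respect to the ring-A pi system); the sp3 carbon of 13 relieves strain during closure and high dilution suppresses oligomers. The only new stereocentre, the C(Br)(OAr) carbon of 13, forms racemic and is erased by zinc, and the target has none. The step needs three selectivities: oxidation of ring A and not ring B, which the halogen choice secures (the dibromophenol is expected to oxidise before the dichlorophenol); O-attack at an ortho C–Br carbon and not at the para carbon, which would need a more strained 15-membered spiro-dienone that zinc returns to 12; and no C–C coupling or third phenol, secured by the ring-B chlorines and the ring-C methyl ether. The two ortho carbons of ring A are equivalent, so no regiochemical choice arises there.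

Step 10
Reactants: 14 bromophenol macrocycle
Product: 15 ring-A benzyl ether of 14
Conditions: BnBr, K2CO3, DMF, 50 °C
Reagents that add atoms: benzyl bromide, BrCc1ccccc1
Why: Williamson etherification of the single free phenol, which lies on the outer rim of the macrocycle, protects it for the palladium step.

Step 11
Reactants: 15 ring-A benzyl ether of 14
Product: 17 macrocycle with the outer ring-A OH free (central ring-A oxygen benzylated; ring B dichloro; ring C OMe), via pinacol boronate 16 (not isolated)
Conditions: B2pin2, Pd(dppf)Cl2, KOAc, dioxane, 90 °C; then H2O2, NaOH, THF–H2O, 0 °C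
Reagents that add atoms: bis(pinacolato)diboron, CC1(C)OB(OC1(C)C)B1OC(C)(C)C(C)(C)O1 (boron of intermediate 16 only); hydrogen peroxide, OO (the new oxygen of 17)
Why: Miyaura borylation should engage the aryl bromide selectively over the hindered, electron-rich aryl chlorides with the dppf catalyst, and oxidation of the boronate with 1,2-aryl migration to oxygen delivers the phenol.

Step 12
Reactants: 17 ring-A monobenzyl ether, ring-B dichloride
Product: 18 ring-C O-methyl ether of the target
Conditions: H2 (3 atm), 10% Pd/C, Et3N, MeOH–THF, 40 °C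
Reagents that add atoms: none
Why: Base-promoted catalytic hydrodechlorination removes both ring-B chlorines and the same catalyst hydrogenolyses the benzyl ether, the diaryl ether bonds being stable.

Step 13
Reactants: 18 ring-C O-methyl ether of the target
Product: 19 target CNP0290892.0
Conditions: BBr3, CH2Cl2, −78 °C to rt; aqueous work-up
Reagents that add atoms: none
Why: Lewis-acid demethylation of the aryl methyl ether with BBr3 should leave the diaryl ethers intact and release the third phenol.

**Compound list**

1 | 3,5-dichloro-4-hydroxybenzaldehyde | O=Cc1cc(Cl)c(O)c(Cl)c1 | starting material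
2 | 4-(benzyloxy)-3,5-dichlorobenzaldehyde | O=Cc1cc(Cl)c(OCc2ccccc2)c(Cl)c1 | intermediate
3 | 2-hydroxy-3-methoxybenzyl alcohol | COc1cccc(CO)c1O | starting material
4 | (2-hydroxy-3-methoxybenzyl)triphenylphosphonium bromide | COc1cccc(C[P+](c2ccccc2)(c2ccccc2)c2ccccc2)c1O.[Br-] | intermediate
5 | 2-[(E)-2-(4-benzyloxy-3,5-dichlorophenyl)ethenyl]-6-methoxyphenol (E drawn) | COc1cccc(/C=C/c2cc(Cl)c(OCc3ccccc3)c(Cl)c2)c1O | intermediate
6 | 2-fluorobenzaldehyde | O=Cc1ccccc1F | starting material
7 | 2-{2-[(E)-2-(4-benzyloxy-3,5-dichlorophenyl)ethenyl]-6-methoxyphenoxy}benzaldehyde | COc1cccc(/C=C/c2cc(Cl)c(OCc3ccccc3)c(Cl)c2)c1Oc1ccccc1C=O | intermediate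
8 | 4-(benzyloxy)benzyl chloride | ClCc1ccc(OCc2ccccc2)cc1 | starting material
9 | [4-(benzyloxy)benzyl]triphenylphosphonium chloride | [Cl-].c1ccc(COc2ccc(C[P+](c3ccccc3)(c3ccccc3)c3ccccc3)cc2)cc1 | intermediate
10 | bis-stilbene bis(benzyl ether), E,E drawn | COc1cccc(/C=C/c2cc(Cl)c(OCc3ccccc3)c(Cl)c2)c1Oc1ccccc1/C=C/c1ccc(OCc2ccccc2)cc1 | intermediate
11 | 2,6-dichloro-4-[2-(2-{2-[2-(4-hydroxyphenyl)ethyl]phenoxy}-3-methoxyphenyl)ethyl]phenol | COc1cccc(CCc2cc(Cl)c(O)c(Cl)c2)c1Oc1ccccc1CCc1ccc(O)cc1 | intermediate
12 | 2,6-dibromo-4-[2-(2-{2-[2-(3,5-dichloro-4-hydroxyphenyl)ethyl]-6-methoxyphenoxy}phenyl)ethyl]phenol | COc1cccc(CCc2cc(Cl)c(O)c(Cl)c2)c1Oc1ccccc1CCc1cc(Br)c(O)c(Br)c1 | intermediate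
13 | bromodienone macrocycle: ring A as 2,6-dibromo-6-aryloxycyclohexa-2,4-dienone, racemic at C(Br)(OAr) | O=C1C(Br)=CC2=CC1(Br)Oc1c(Cl)cc(cc1Cl)CCc1cccc(OC)c1Oc1ccccc1CC2 | intermediate (not isolated)
14 | bromophenol macrocycle: Br in place of the outer ring-A OH, ring B 3,5-dichloro, ring C OMe | Brc1cc2cc(c1O)Oc1c(Cl)cc(cc1Cl)CCc1cccc(OC)c1Oc1ccccc1CC2 | intermediate
15 | ring-A benzyl ether of 14 | Brc1cc2cc(c1OCc1ccccc1)Oc1c(Cl)cc(cc1Cl)CCc1cccc(OC)c1Oc1ccccc1CC2 | intermediate
16 | pinacol boronate (Bpin in place of Br of 15) | CC1(C)OB(OC1(C)C)c1cc2cc(c1OCc1ccccc1)Oc1c(Cl)cc(cc1Cl)CCc1cccc(OC)c1Oc1ccccc1CC2 | intermediate (not isolated)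
17 | macrocycle with outer ring-A OH free, central ring-A O-benzyl, ring B dichloro, ring C OMe | Oc1cc2cc(c1OCc1ccccc1)Oc1c(Cl)cc(cc1Cl)CCc1cccc(OC)c1Oc1ccccc1CC2 | intermediate
18 | ring-C O-methyl ether of the target | Oc1cc2cc(c1O)Oc1ccc(cc1)CCc1cccc(OC)c1Oc1ccccc1CC2 | intermediate
19 | CNP0290892.0 | Oc1cc2cc(c1O)Oc1ccc(cc1)CCc1cccc(O)c1Oc1ccccc1CC2 | target

**Totals**

Total step count: 13. Longest linear sequence: 11 steps (steps 1, 3, 4, 6, 7, 8, 9, 10, 11, 12, 13 from compound 1); steps 2 and 5 are one-step branches.

**Steps most likely to fail**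

1. Step 9. The ring closure may lose to intermolecular coupling (oligomers), the phenoxonium ion may be intercepted by methanol or at the para carbon, or the ring-B phenol may be oxidised instead and give the regioisomeric ether. The fallback changes the approach to a non-oxidative copper-mediated Ullmann macro-etherification on a ring A that already carries its oxygens, with no halogen helpers on ring B. It sets out from 4 (and 6) and comes back to the route at 19. Wittig reaction of 4 with commercial 4-(benzyloxy)benzaldehyde (KOtBu, THF) should give 2-[(E)-2-(4-benzyloxyphenyl)ethenyl]-6-methoxyphenol F1. SNAr of F1 with 6 (K2CO3, DMF, 120 °C) should give 2-{2-[(E)-2-(4-benzyloxyphenyl)ethenyl]-6-methoxyphenoxy}benzaldehyde F2. Commercial 3-bromo-4,5-dimethoxybenzaldehyde is reduced (NaBH4, MeOH) to (3-bromo-4,5-dimethoxyphenyl)methanol F3 and converted with PPh3·HBr (MeCN, reflux) into (3-bromo-4,5-dimethoxybenzyl)triphenylphosphonium bromide F4. Wittig reaction of F2 with F4 (KOtBu, THF) should give the bromo-dimethoxy bis-stilbene F5. Diimide reduction (TsNHNH2, NaOAc, DME–H2O, reflux) saturates both alkenes without touching the aryl bromide and gives the saturated benzyl ether F6. BCl3 with pentamethylbenzene (CH2Cl2, −78 °C) removes the benzyl group and gives 4-[2-(2-{2-[2-(3-bromo-4,5-dimethoxyphenyl)ethyl]phenoxy}-3-methoxyphenyl)ethyl]phenol F7. Intramolecular Ullmann coupling (CuI, N,N-dimethylglycine, Cs2CO3, dioxane, 100 °C, high dilution) closes the same ring-A carbon–oxygen bond and should give the tri-O-methyl ether of the target F8. BBr3 (CH2Cl2, −78 °C to rt) cleaves all three methyl ethers to 19.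

2. Step 7. Hydrogenolytic loss of ring-B chlorine may set in before both benzyl ethers are cleaved, which would destroy the differentiation of the two phenols needed in step 9. The fallback separates the two tasks and uses no catalytic hydrogenation; it sets out from 10 and comes back at 11. Diimide reduction (TsNHNH2, NaOAc, DME–H2O, reflux) should give the saturated bis(benzyl ether) F9, and BCl3 with pentamethylbenzene (CH2Cl2, −78 °C) then removes both benzyl groups, leaving the chlorines and the methyl ether, to give 11.

3. Step 11. Oxidative addition at the electron-rich, ortho-alkoxy aryl bromide may stall, or protodebromination may compete during borylation. The fallback replaces the C–B/oxidation sequence by a direct copper-catalysed Ullmann-type hydroxylation of the aryl bromide (CuI, 8-hydroxyquinoline-type ligand, KOH, DMSO–H2O, 100 °C), conditions under which aryl chlorides do not react. It sets out from 15 and comes back at 17, and it makes no new compound (F0).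

**Further compounds**

F1 | step 9 | 2-[(E)-2-(4-benzyloxyphenyl)ethenyl]-6-methoxyphenol | COc1cccc(/C=C/c2ccc(OCc3ccccc3)cc2)c1O
F2 | step 9 | 2-{2-[(E)-2-(4-benzyloxyphenyl)ethenyl]-6-methoxyphenoxy}benzaldehyde | COc1cccc(/C=C/c2ccc(OCc3ccccc3)cc2)c1Oc1ccccc1C=O
F3 | step 9 | (3-bromo-4,5-dimethoxyphenyl)methanol | COc1cc(CO)cc(Br)c1OC
F4 | step 9 | (3-bromo-4,5-dimethoxybenzyl)triphenylphosphonium bromide | COc1cc(C[P+](c2ccccc2)(c2ccccc2)c2ccccc2)cc(Br)c1OC.[Br-]
F5 | step 9 | 1-bromo-2,3-dimethoxy-5-[(E)-2-(2-{2-[(E)-2-(4-benzyloxyphenyl)ethenyl]-6-methoxyphenoxy}phenyl)ethenyl]benzene | COc1cccc(/C=C/c2ccc(OCc3ccccc3)cc2)c1Oc1ccccc1/C=C/c1cc(Br)c(OC)c(OC)c1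
F6 | step 9 | 1-bromo-2,3-dimethoxy-5-[2-(2-{2-[2-(4-benzyloxyphenyl)ethyl]-6-methoxyphenoxy}phenyl)ethyl]benzene | COc1cccc(CCc2ccc(OCc3ccccc3)cc2)c1Oc1ccccc1CCc1cc(Br)c(OC)c(OC)c1
F7 | step 9 | 4-[2-(2-{2-[2-(3-bromo-4,5-dimethoxyphenyl)ethyl]phenoxy}-3-methoxyphenyl)ethyl]phenol | COc1cccc(CCc2ccc(O)cc2)c1Oc1ccccc1CCc1cc(Br)c(OC)c(OC)c1
F8 | step 9 | tri-O-methyl ether of the target | COc1cc2cc(c1OC)Oc1ccc(cc1)CCc1cccc(OC)c1Oc1ccccc1CC2
F9 | step 7 | 2-(benzyloxy)-1,3-dichloro-5-[2-(2-{2-[2-(4-benzyloxyphenyl)ethyl]phenoxy}-3-methoxyphenyl)ethyl]benzene | COc1cccc(CCc2cc(Cl)c(OCc3ccccc3)c(Cl)c2)c1Oc1ccccc1CCc1ccc(OCc2ccccc2)cc1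
F0 | step 11 | none | none
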